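## Retrosynthetic overview

1. The acid comes from one-pot desilylation/oxidation of a TBS-protected 2-hydroxyethyl arm; the (5E)-alkene comes from a Julia–Kocienski olefination of a dioxolane aldehyde with a (4E)-5-phenylpent-4-enyl tetrazolyl sulfone.
2. The aldehyde comes from ozonolysis of a terminal vinyl group that passes through ring formation as a spectator.
3. The 1,2-dioxolane (the only ring that is built) comes from a formal [3+2] cycloaddition of a peroxycarbenium ion (C3–O–O) with a 1,1-disubstituted alkene (C4–C5).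
4. The alkene partner comes from (R)-citronellic acid, which supplies the side-chain stereocentre; the peroxycarbenium precursor comes from 3-methylbut-3-en-1-ol by ozonolysis in methanol.
5. Both ring stereocentres arise in the single ring-forming step. The bought (R)-methyl centre does not bias them, but it makes all ring isomers diastereomers, so the wanted cis isomer is taken by separation.

Assumption: (R)-(+)-citronellic acid, 3-methylbut-3-en-1-ol and (4E)-5-phenylpent-4-en-1-ol are taken as catalogue compounds; the target is read from the SMILES as the (3R,5R)-dioxolane with cis ring methyls and a (2R) side-chain centre.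

## Route

Step 1
Reactants: 1 (3R)-3,7-dimethyloct-6-enoic acid
Product: 2 (4R)-4,8-dimethylnon-7-en-2-one
Conditions: MeLi (2.2 equiv), Et2O, 0 °C to rt; inverse quench into cold aq. HCl
Reagents that add atoms: methyllithium, [Li]C
Why: Addition of an organolithium to a lithium carboxylate stops at the dilithium gem-diolate, which gives the methyl ketone only on quench, and the non-enolisable β-stereocentre bought in 1 is untouched.

Step 2
Reactants: 2 (4R)-4,8-dimethylnon-7-en-2-one
Product: 3 (4R)-4-methyl-6-oxoheptanal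
Conditions: O3, CH2Cl2, −78 °C; then Me2S, −78 °C to rt
Reagents that add atoms: ozone, [O-][O+]=O
Why: Ozonolysis with reductive work-up cleaves the only C=C to the aldehyde and leaves the ketone and the stereocentre alone.

Step 3
Reactants: 3 (4R)-4-methyl-6-oxoheptanal
Product: 5 (4R)-2,4-dimethylocta-1,7-diene, via keto-alkene 4 (not isolated)
Conditions: Ph3PCH3Br (3.0 equiv), KOC(CH3)3 (2.9 equiv), THF, 0 °C; add 3 at −78 °C, then rt to 40 °C
Reagents that add atoms: methyltriphenylphosphonium bromide, C[P+](c1ccccc1)(c1ccccc1)c1ccccc1.[Br-]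
Why: Wittig methylenation takes the aldehyde at −78 °C (faster than aldol chemistry of the keto-aldehyde) and the methyl ketone on warming, giving in one flask the 1,1-disubstituted alkene needed for ring formation and a monosubstituted vinyl group that serves as a masked aldehyde.

Step 4
Reactants: 6 3-methylbut-3-en-1-ol
Product: 7 tert-butyldimethyl[(3-methylbut-3-en-1-yl)oxy]silane
Conditions: TBSCl, imidazole, CH2Cl2, 0 °C to rt
Reagents that add atoms: tert-butyldimethylsilyl chloride, CC(C)(C)[Si](C)(C)Cl
Why: Standard silylation of a primary alcohol; the silyl ether is the latent carboxyl group and survives every step up to the last.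

Step 5
Reactants: 7 tert-butyldimethyl[(3-methylbut-3-en-1-yl)oxy]silane
Product: 9 4-[(tert-butyldimethylsilyl)oxy]-2-methoxybutan-2-yl hydroperoxide, via carbonyl oxide 8 (not isolated)
Conditions: O3, CH2Cl2/MeOH (4:1), −78 °C; N2 purge; concentrate below rt
Reagents that add atoms: ozone, [O-][O+]=O; methanol, CO
Why: Criegee ozonolysis in methanol splits the primary ozonide of a 1,1-disubstituted alkene into formaldehyde and the ketone oxide, which methanol traps as the α-methoxy hydroperoxide (racemic; this centre becomes planar again in step 7).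

Step 6
Reactants: 9 4-[(tert-butyldimethylsilyl)oxy]-2-methoxybutan-2-yl hydroperoxide
Product: 10 tert-butyl{3-methoxy-3-[(triethylsilyl)peroxy]butoxy}dimethylsilane
Conditions: Et3SiCl, imidazole, DMF, 0 °C
Reagents that add atoms: chlorotriethylsilane, CC[Si](Cl)(CC)CC
Why: O-Silylation of the hydroperoxide gives the silyl peroxyketal whose methoxy group can be ionised selectively and whose silyl group is released on ring closure.

Step 7
Reactants: 5 (4R)-2,4-dimethylocta-1,7-diene; 10 tert-butyl{3-methoxy-3-[(triethylsilyl)peroxy]butoxy}dimethylsilane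
Product: 13 tert-butyl{2-[(3S,5R)-3,5-dimethyl-5-[(2R)-2-methylhex-5-en-1-yl]-1,2-dioxolan-3-yl]ethoxy}dimethylsilane, via peroxycarbenium ion 11 (not isolated), via tertiary carbocation 12 (not isolated)
Conditions: 5 (1.0 equiv), 10 (1.5 equiv), SnCl4 (1.5 equiv), CH2Cl2, −78 °C, 1 h; aq. NaHCO3; silica gel, then preparative HPLC
Reagents that add atoms: none
Why: Formal [3+2] cycloaddition (peroxycarbenium–alkene annulation) in which SnCl4 removes methoxide, the 1,1-disubstituted alkene adds through its CH2 terminus (the vinyl group is far less nucleophilic) and the resulting tertiary cation is closed by the silylperoxy oxygen with loss of the silyl group, so both ring stereocentres form here without useful bias from the remote (R)-methyl centre and the cis-dimethyl (3S,5R) isomer is isolated from four diastereomers that are separable without a chiral agent only because the bought centre is already present.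

Step 8
Reactants: 13 tert-butyl{2-[(3S,5R)-3,5-dimethyl-5-[(2R)-2-methylhex-5-en-1-yl]-1,2-dioxolan-3-yl]ethoxy}dimethylsilane
Product: 14 (4R)-5-[(3R,5S)-5-{2-[(tert-butyldimethylsilyl)oxy]ethyl}-3,5-dimethyl-1,2-dioxolan-3-yl]-4-methylpentanal
Conditions: O3, CH2Cl2/MeOH (4:1), NaHCO3, −78 °C; then Me2S, −78 °C to rt
Reagents that add atoms: ozone, [O-][O+]=O
Why: Ozonolysis of the only remaining C=C unveils the aldehyde; dialkyl peroxides and silyl ethers are inert to ozone and to Me2S (a phosphine work-up is avoided because phosphines deoxygenate peroxides).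

Step 9
Reactants: 15 (4E)-5-phenylpent-4-en-1-ol
Product: 16 1-phenyl-5-{[(4E)-5-phenylpent-4-en-1-yl]sulfanyl}-1H-tetrazole
Conditions: 1-phenyl-1H-tetrazole-5-thiol, PPh3, DIAD, THF, 0 °C to rt
Reagents that add atoms: 1-phenyl-1H-tetrazole-5-thiol, Sc1nnnn1-c1ccccc1
Why: Mitsunobu thioetherification of a primary alcohol with the acidic tetrazole thiol.

Step 10
Reactants: 16 1-phenyl-5-{[(4E)-5-phenylpent-4-en-1-yl]sulfanyl}-1H-tetrazole
Product: 17 1-phenyl-5-{[(4E)-5-phenylpent-4-en-1-yl]sulfonyl}-1H-tetrazole
Conditions: (NH4)6Mo7O24·4H2O (10 mol %), 30% aq. H2O2, EtOH, 0 °C to rt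
Reagents that add atoms: hydrogen peroxide, OO
Why: Molybdate-catalysed peroxide oxidation takes the sulfide to the sulfone without epoxidising the styrenyl alkene.

Step 11
Reactants: 14 (4R)-5-[(3R,5S)-5-{2-[(tert-butyldimethylsilyl)oxy]ethyl}-3,5-dimethyl-1,2-dioxolan-3-yl]-4-methylpentanal; 17 1-phenyl-5-{[(4E)-5-phenylpent-4-en-1-yl]sulfonyl}-1H-tetrazole
Product: 18 tert-butyl{2-[(3S,5R)-3,5-dimethyl-5-[(2R,5E,9E)-2-methyl-10-phenyldeca-5,9-dien-1-yl]-1,2-dioxolan-3-yl]ethoxy}dimethylsilane
Conditions: 17 (1.3 equiv), KN(SiMe3)2 (1.25 equiv), DME, −60 °C, 30 min; add 14; −60 °C to rt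
Reagents that add atoms: none
Why: Julia–Kocienski olefination, in which the sulfonyl carbanion adds to the aldehyde and Smiles rearrangement with loss of SO2 and the tetrazolyl oxide gives the alkene with high E selectivity (potassium counter-ion in DME), while the hindered tertiary dialkyl peroxide should tolerate the stabilised carbanion at low temperature and no stereocentre is touched.

Step 12
Reactants: 18 tert-butyl{2-[(3S,5R)-3,5-dimethyl-5-[(2R,5E,9E)-2-methyl-10-phenyldeca-5,9-dien-1-yl]-1,2-dioxolan-3-yl]ethoxy}dimethylsilane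
Product: 19 2-[(3R,5R)-3,5-dimethyl-5-[(2R,5E,9E)-2-methyl-10-phenyldeca-5,9-dien-1-yl]-1,2-dioxolan-3-yl]acetic acid
Conditions: CrO3, H2SO4, H2O (3 equiv of hexavalent chromium), acetone, 0 °C to rt
Reagents that add atoms: water, O
Why: Jones oxidation, in which the aqueous acid cleaves the primary silyl ether and chromic acid oxidises the freed alcohol through the aldehyde hydrate to the acid; both ring carbons are quaternary, so nothing can epimerise (the descriptor at C3 changes from S to R only because the arm gains priority).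

## Compound list

1 | (3R)-3,7-dimethyloct-6-enoic acid, (R)-citronellic acid | C[C@H](CCC=C(C)C)CC(=O)O | starting material
2 | (4R)-4,8-dimethylnon-7-en-2-one | C[C@H](CCC=C(C)C)CC(C)=O | intermediate
3 | (4R)-4-methyl-6-oxoheptanal | C[C@H](CCC=O)CC(C)=O | intermediate
4 | keto-alkene, (4R)-4-methyloct-7-en-2-one | C[C@H](CCC=C)CC(C)=O | intermediate
5 | (4R)-2,4-dimethylocta-1,7-diene | C[C@H](CCC=C)CC(C)=C | intermediate
6 | 3-methylbut-3-en-1-ol | CC(=C)CCO | starting material
7 | tert-butyldimethyl[(3-methylbut-3-en-1-yl)oxy]silane | CC(=C)CCO[Si](C)(C)C(C)(C)C | intermediate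
8 | carbonyl oxide, 4-[(tert-butyldimethylsilyl)oxy]butan-2-one O-oxide | CC(CCO[Si](C)(C)C(C)(C)C)=[O+][O-] | intermediate
9 | 4-[(tert-butyldimethylsilyl)oxy]-2-methoxybutan-2-yl hydroperoxide (racemic) | CC(OC)(CCO[Si](C)(C)C(C)(C)C)OO | intermediate
10 | tert-butyl{3-methoxy-3-[(triethylsilyl)peroxy]butoxy}dimethylsilane (racemic) | CC(OC)(CCO[Si](C)(C)C(C)(C)C)OO[Si](CC)(CC)CC | intermediate
11 | peroxycarbenium ion, {4-[(tert-butyldimethylsilyl)oxy]butan-2-ylidene}[(triethylsilyl)oxy]oxidanium | CC(CCO[Si](C)(C)C(C)(C)C)=[O+]O[Si](CC)(CC)CC | intermediate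
12 | tertiary carbocation, (5R)-11-[(tert-butyldimethylsilyl)oxy]-5,7,9-trimethyl-9-[(triethylsilyl)peroxy]undec-1-en-7-ylium | C[C@H](CCC=C)C[C+](C)CC(C)(CCO[Si](C)(C)C(C)(C)C)OO[Si](CC)(CC)CC | intermediate
13 | tert-butyl{2-[(3S,5R)-3,5-dimethyl-5-[(2R)-2-methylhex-5-en-1-yl]-1,2-dioxolan-3-yl]ethoxy}dimethylsilane (ring methyls cis) | C[C@H](CCC=C)C[C@]1(C)C[C@](C)(CCO[Si](C)(C)C(C)(C)C)OO1 | intermediate
14 | (4R)-5-[(3R,5S)-5-{2-[(tert-butyldimethylsilyl)oxy]ethyl}-3,5-dimethyl-1,2-dioxolan-3-yl]-4-methylpentanal | C[C@H](CCC=O)C[C@]1(C)C[C@](C)(CCO[Si](C)(C)C(C)(C)C)OO1 | intermediate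
15 | (4E)-5-phenylpent-4-en-1-ol | OCCC/C=C/c1ccccc1 | starting material
16 | 1-phenyl-5-{[(4E)-5-phenylpent-4-en-1-yl]sulfanyl}-1H-tetrazole | C(CC/C=C/c1ccccc1)Sc1nnnn1-c1ccccc1 | intermediate
17 | 1-phenyl-5-{[(4E)-5-phenylpent-4-en-1-yl]sulfonyl}-1H-tetrazole | O=S(=O)(CCC/C=C/c1ccccc1)c1nnnn1-c1ccccc1 | intermediate
18 | tert-butyl{2-[(3S,5R)-3,5-dimethyl-5-[(2R,5E,9E)-2-methyl-10-phenyldeca-5,9-dien-1-yl]-1,2-dioxolan-3-yl]ethoxy}dimethylsilane | C[C@H](CC/C=C/CC/C=C/c1ccccc1)C[C@]1(C)C[C@](C)(CCO[Si](C)(C)C(C)(C)C)OO1 | intermediate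
19 | 2-[(3R,5R)-3,5-dimethyl-5-[(2R,5E,9E)-2-methyl-10-phenyldeca-5,9-dien-1-yl]-1,2-dioxolan-3-yl]acetic acid | C[C@H](CC/C=C/CC/C=C/c1ccccc1)C[C@]1(C)C[C@](C)(CC(=O)O)OO1 | target

## Step count and risks

Total step count: 12 (steps 1–12).
Longest linear sequence: 7 steps (1, 2, 3, 7, 8, 11, 12) from compound 1.

Steps most likely to fail:

Step 7. Two things can go wrong. The silyl ether oxygen can compete with the silylperoxy oxygen for the tertiary cation and close a six-membered ether. The ring stereochemistry is also essentially unbiased, so about a quarter of the annulated material at best is the wanted isomer, and the two cis isomers will need HPLC. The fallback reverses the polarity of the annulation; it sets out from 3 and comes back at 13. The methylenation of 3 is stopped at the aldehyde (1.05 equiv Ph3P=CH2, THF, −78 °C) and keto-alkene 4 is isolated. Its ketone is converted with HC(OCH3)3 and catalytic TsOH in MeOH into the dimethyl ketal (5R)-7,7-dimethoxy-5-methyloct-1-ene F1. One methoxy group is exchanged with ethereal H2O2 (catalytic TsOH) to give (4R)-2-methoxy-4-methyloct-7-en-2-yl hydroperoxide F2. Silylation (Et3SiCl, imidazole) gives triethyl{[(4R)-2-methoxy-4-methyloct-7-en-2-yl]peroxy}silane F3, which is treated with alkene 7 and SnCl4 at −78 °C. The tertiary cation now sits on the carbon that carries the silyloxyethyl arm, where the ether oxygen could only close a four-membered ring. The product is again 13, with the same isomer separation.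

Step 11. The sulfonyl carbanion or residual amide base may attack the O–O bond, or the aldehyde may enolise. The fallback moves the olefination ahead of ring formation; it sets out from 3 and comes back at 18. The potassium anion of 17 is added to keto-aldehyde 3 at −78 °C, where the aldehyde reacts and the methyl ketone does not, giving (4R,7E,11E)-4-methyl-12-phenyldodeca-7,11-dien-2-one F4. The ketone is methylenated (Ph3P=CH2) to [(1E,5E,9R)-9,11-dimethyldodeca-1,5,11-trien-1-yl]benzene F5. F5 is annulated with 10 and SnCl4 to reach 18 directly. The cost is some competition from the styrenyl double bond for the peroxycarbenium ion; the gain is that no ozonolysis or carbanion chemistry is run on a peroxide.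

Step 12. Chromic acid may attack the styrene or the skipped diene, or desilylation may lag behind oxidation. The fallback is stepwise and chromium-free; it sets out from 18 and comes back at 19. HF·pyridine in THF gives 2-[(3S,5R)-3,5-dimethyl-5-[(2R,5E,9E)-2-methyl-10-phenyldeca-5,9-dien-1-yl]-1,2-dioxolan-3-yl]ethan-1-ol F6. Dess–Martin periodinane with NaHCO3 in CH2Cl2 gives 2-[(3R,5R)-3,5-dimethyl-5-[(2R,5E,9E)-2-methyl-10-phenyldeca-5,9-dien-1-yl]-1,2-dioxolan-3-yl]acetaldehyde F7. Pinnick oxidation (NaClO2, NaH2PO4, 2-methyl-2-butene, t-BuOH/H2O) then gives 19.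

## Further compounds

F1 | step 7 | (5R)-7,7-dimethoxy-5-methyloct-1-ene | C[C@H](CCC=C)CC(C)(OC)OC
F2 | step 7 | (4R)-2-methoxy-4-methyloct-7-en-2-yl hydroperoxide (C2 epimers) | C[C@H](CCC=C)CC(C)(OC)OO
F3 | step 7 | triethyl{[(4R)-2-methoxy-4-methyloct-7-en-2-yl]peroxy}silane (C2 epimers) | C[C@H](CCC=C)CC(C)(OC)OO[Si](CC)(CC)CC
F4 | step 11 | (4R,7E,11E)-4-methyl-12-phenyldodeca-7,11-dien-2-one | C[C@H](CC/C=C/CC/C=C/c1ccccc1)CC(C)=O
F5 | step 11 | [(1E,5E,9R)-9,11-dimethyldodeca-1,5,11-trien-1-yl]benzene | C[C@H](CC/C=C/CC/C=C/c1ccccc1)CC(C)=C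
F6 | step 12 | 2-[(3S,5R)-3,5-dimethyl-5-[(2R,5E,9E)-2-methyl-10-phenyldeca-5,9-dien-1-yl]-1,2-dioxolan-3-yl]ethan-1-ol | C[C@H](CC/C=C/CC/C=C/c1ccccc1)C[C@]1(C)C[C@](C)(CCO)OO1
F7 | step 12 | 2-[(3R,5R)-3,5-dimethyl-5-[(2R,5E,9E)-2-methyl-10-phenyldeca-5,9-dien-1-yl]-1,2-dioxolan-3-yl]acetaldehyde | C[C@H](CC/C=C/CC/C=C/c1ccccc1)C[C@]1(C)C[C@](C)(CC=O)OO1
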